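The constants were drawn at random within sensible limits; no experiment stands behind them.

In the first seconds of alpha each unit of starting material, the limiting reagent, can turn several ways, so we keep a ledger in units of its charge.

the same everywhere: protic impurity 0.100 mM; enzyme 0.02 mol%
- alpha: starting material 5.0 mM; time 20 s; everything together in a closed stirred flask, run for 20 s
- theta: starting material 5.0 mM (fed, over 20.0 s); time 20 s; a stirred flask in which starting material is dosed at a steady rate over 20.0 s without added volume, worked up at 20 s
- zeta: starting material 5.0 mM; a single well-mixed tank run continuously and read at steady state, 20 s in it on average

    enzyme + target → enzyme + over-reaction product (k1 = 6700 L mol⁻¹ s⁻¹)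
    2 starting material → homo dimer (k2 = 13 L mol⁻¹ s⁻¹)
    starting material + enzyme → target + enzyme, rate k3*[starting material]*[enzyme]/(1 + ([starting material]/Km3)) (Km3 = 4.5 mM, k3 = 1.2 × 10⁶ L mol⁻¹ s⁻¹)
    starting material + protic impurity → quenched substrate (k4 = 830 L mol⁻¹ s⁻¹)

- percent here means starting material units held: one homo dimer counts as two
- for a step with 2 of a species take k times the square, and two of it per event
- the stated concentrations are those of everything mixed, before any reaction; amounts are the same in each set-up
- the feed brings no volume worth counting
- run time (alpha): 20 s

- order of the set-ups by the amount of target at the outlet or at the end, in percent of the starting material put in, highest first (alpha / theta / zeta)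
- amount of target at the outlet or at the end, in percent of the starting material put in, alpha
- amount of target at the outlet or at the end, in percent of the starting material put in, theta
- amount of target at the outlet or at the end, in percent of the starting material put in, zeta

1. In alpha the enzyme stands at 0.00100 mM, so the branching ratio (a selectivity factor), starting material going to target over starting material going to homo dimer, is 4.37 at the charge, and it drifts higher, to 11.9, at half the charge.

2. We take one over one plus this ratio at full, half and zero charge, with Simpson weights 1, 4, 1, and so get the dimer share, the fraction of the charge that leaves as homo dimer while the charge runs down: 8.28%.

3. At the charge in alpha the protic impurity is consumed at 4.15 s⁻¹, faster than starting material converts to target at 0.568 s⁻¹, so we book its equivalent, 2.00%, as quenched substrate, here and in the two other set-ups.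

4. The remaining 89.7% of alpha becomes target, which decays pseudo-first-order at 0.00670 s⁻¹, with a half-life of 100 s, longer than the run. Charging the whole 20 s against it, the books close at 78.5% target and 11.3% over-reaction product.

5. In theta and zeta, starting material should hold near 0.208 mM, which books 4.17% unconverted and a dimer share of 0.470%. Target waits half the run on average in theta, giving 87.3%, and the tank's spread of ages gives zeta 82.3%. We commit to theta, then zeta, then alpha.

The forecast gave theta > zeta > alpha with 79.4%, 87.8% and 82.8% for alpha, theta and zeta, each above our figure, holding that “the outcome turns mainly on how long target sits in the vessel”.

The simulation gives 79.4% for alpha, 87.6% for theta and 82.8% for zeta, in the order theta > zeta > alpha. At 20.0 s alpha holds 7.99% as homo dimer, against our dimer share of 8.28%. The neighbour flask is alpha with enzyme at 0.005 mol%, a quarter of the loading, so its ratios become 1.09 and 2.97 and its dimer share 24.8%. That flask, computed, holds 23.8% as homo dimer and 72.0% as target.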